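I followed the incoming ligand.

| setting | ochre | red | violet | epsilon | zeta | theta |
|---|---|---|---|---|---|---|
| starting complex | 12 mM | 12 mM | 12 mM | 12 mM | 12 mM | 12 mM |
| incoming ligand | 5 mM | 17 mM | 57 mM | 9.60 mM | 6.00 mM | 48.0 mM |
| leaving ligand | 12 mM | 12 mM | 12 mM | 12.0 mM | 12.0 mM | 12.0 mM |
| remark | run made earlier | run made earlier | run made earlier |  |  |  |
| time |  |  |  | 40 h | 40 h | 40 h |

| run | time / h | complex with two exchanged / % | complex with one exchanged / % | starting complex / % |
|---|---|---|---|---|
| ochre | 2.50 | 0 | 12.8 | 37.6 |
| ochre | 4.00 | 0.2 | 13.7 | 37.3 |
| ochre | 8.00 | 2.8 | 13.2 | 39.9 |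
| ochre | 15.0 | 0 | 14.2 | 38.3 |
| ochre | 30.0 | 0.9 | 13.8 | 39.9 |
| red | 2.50 | 0.6 | 39.2 | 29.1 |
| red | 4.00 | 1.0 | 39.3 | 26.4 |
| red | 8.00 | 1.0 | 38.7 | 25.4 |
| red | 15.0 | 1.6 | 39.0 | 27.0 |
| red | 30.0 | 1.5 | 37.9 | 27.5 |
| violet | 2.50 | 11.7 | 70.8 | 8.1 |
| violet | 4.00 | 13.5 | 71.4 | 8.6 |
| violet | 8.00 | 10.7 | 69.5 | 8.1 |
| violet | 15.0 | 12.6 | 68.7 | 9.3 |
| violet | 30.0 | 12.6 | 69.4 | 8.0 |

(readings scatter by 1 percentage point)

- which of these holds the largest part of the starting complex at the end of epsilon (starting complex / complex with two exchanged / complex with one exchanged)
- which of these holds the largest part of the starting complex at the end of zeta (starting complex / complex with two exchanged / complex with one exchanged)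
- which of these holds the largest part of the starting complex at the end of theta (starting complex / complex with two exchanged / complex with one exchanged)
- complex with two exchanged at the end of theta, in percent of the starting complex charged

- steps that have been proposed: starting complex + incoming ligand -> leaving ligand + complex with one exchanged; complex with one exchanged + incoming ligand -> leaving ligand + complex with two exchanged; starting complex <-> dormant form; incoming ligand -> decomposed reagent

In the violet run the readings stood still from 2.50 h to 30.0 h, so I closed its books at the last reading. Of 57 mM of incoming ligand charged, 8.33 mM sat on complex with one exchanged and 3.02 mM on complex with two exchanged, and I booked the remaining 45.6 mM to decomposed reagent, a loss larger than what the complex took, and since the violet readings still showed 8.0% of starting complex after they had stopped moving, I treated incoming ligand as the limiting reagent.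

Going to logarithms, the violet run gave 0.0131 mM⁻¹ as capture decades: the powers of ten by which the unexchanged complex, free starting complex plus dormant form, falls per mM of incoming ligand charged. The red run gave 0.0128 mM⁻¹ and the ochre run 0.0138 mM⁻¹, which I read as one value within the scatter. From the violet readings I also took 44.4% of the unexchanged complex as free, and a ratio of two-exchanged to one-exchanged of 0.182, which I scaled with the charge.

For theta I reckoned 23.6% unexchanged, a ratio of 0.153, 10.1% with two exchanged and 66.3% with one, which put 10.4 mM of ligand on complex and 37.6 mM into decomposed reagent. For epsilon I reckoned 33.3% free against 24.3% with one exchanged, and for zeta 37.1% against 16.2%.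

The forecast, holding that “The incoming ligand has simply decomposed”, named starting complex for epsilon, starting complex for zeta, complex with one exchanged for theta and 9.5% of complex with two exchanged in theta, a little below my figure.

The flasks gave starting complex in epsilon at 34.2% against 24.4% with one exchanged, starting complex in zeta at 38.1% against 16.1%, and complex with one exchanged in theta at 67.6%, with 9.25% of complex with two exchanged and 37.7 mM of decomposed reagent.

    starting complex + incoming ligand → leaving ligand + complex with one exchanged (k = 9.30 L mol⁻¹ min⁻¹)
    complex with one exchanged + incoming ligand → leaving ligand + complex with two exchanged (k = 0.850 L mol⁻¹ min⁻¹)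
    starting complex ⇌ dormant form (K = 1.20, k = 0.0700 min⁻¹)
    incoming ligand → decomposed reagent (k = 0.170 min⁻¹)

Theta stopped short of full exchange through the conversion of incoming ligand into decomposed reagent: the same run without that step ended with 100% of complex with two exchanged instead of 9.25%. A neighbour flask like theta but charged with 190 mM of incoming ligand got from the capture decades 2.49 powers of ten, or 0.329% unexchanged. That neighbour flask held 1.02% free and 1.22% dormant, together 2.24%, which is more than the capture decades gave, so at this charge they missed, and in it complex with two exchanged led at 51.8% against 46.0% with one exchanged.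

The earlier runs and the new flask were generated by integration with constants of no real substance.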